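**Strategy**

Each 2-aryl-2,3-dihydrobenzofuran is cut at C2–C3. C3, the ring carbon bound to the fused arene and carrying CH2OH, becomes the carbene carbon of an aryl diazoacetate; C2, flanked by ring oxygen O1 and an aryl ring, becomes the benzylic OCH2 of an aryl benzyl ether lying 1,5 to it. Because the two furan rings repeat this pattern with the same configuration, one chiral dirhodium catalyst performs a double intramolecular C–H insertion on a linear bis(diazoester), assembled from vanillin acetate and two 5-iodovanillin units, closing both oxygen rings and setting both C2 centres. Base equilibration then sets C3 trans and one hydride reduction delivers all three CH2OH groups.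

Key step: step 7

Assumption: the facial sense of the insertion is taken from simple 2-(benzyloxy)aryl diazoacetates, for which the (S)-configured N-phthaloyl-tert-leucinate catalyst is taken to give the (2R)-cis ester; the (R)-configured catalyst is therefore specified to reach 2S.

**Route**

Step 1
Reactants: 1 5-iodovanillin (4-hydroxy-3-iodo-5-methoxybenzaldehyde); 2 ethyl (triphenylphosphoranylidene)acetate
Product: 3 ethyl (E)-3-(4-hydroxy-3-iodo-5-methoxyphenyl)prop-2-enoate (ethyl 5-iodoferulate)
Conditions: 2 (1.5 equiv), toluene, 90 °C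
Reagents that add atoms: ethyl (triphenylphosphoranylidene)acetate (2), CCOC(=O)C=P(c1ccccc1)(c1ccccc1)c1ccccc1
Why: Wittig olefination with a stabilised ylide should give the (E)-acrylate selectively and tolerates the free, hindered phenol.

Step 2
Reactants: 4 vanillin acetate (4-formyl-2-methoxyphenyl acetate)
Product: 5 4-(hydroxymethyl)-2-methoxyphenyl acetate
Conditions: NaBH4 (0.5 equiv), THF/EtOH, 0 °C, prompt quench with aq. NH4Cl
Reagents that add atoms: none
Why: Chemoselective borohydride reduction, since the aldehyde is reduced far faster than the aryl acetate is attacked at 0 °C.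

Step 3
Reactants: 1 5-iodovanillin; 5 4-(hydroxymethyl)-2-methoxyphenyl acetate
Product: 6 4-[(4-formyl-2-iodo-6-methoxyphenoxy)methyl]-2-methoxyphenyl acetate
Conditions: PPh3 (1.3 equiv), DIAD (1.3 equiv), THF, 0 °C to rt
Reagents that add atoms: none
Why: Mitsunobu etherification, in which the acidic phenol of 1 (ortho positions blocked by I and OMe) displaces the activated primary benzylic oxyphosphonium while the neutral conditions spare acetate and aldehyde.

Step 4
Reactants: 6 4-[(4-formyl-2-iodo-6-methoxyphenoxy)methyl]-2-methoxyphenyl acetate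
Product: 7 4-{[4-(hydroxymethyl)-2-iodo-6-methoxyphenoxy]methyl}-2-methoxyphenyl acetate
Conditions: NaBH4 (0.5 equiv), THF/EtOH, 0 °C, prompt quench with aq. NH4Cl
Reagents that add atoms: none
Why: Borohydride reduction of the aryl aldehyde to the benzylic alcohol, done after the phenol is etherified so that no para-quinone methide can form, with aryl iodide and acetate untouched at 0 °C.

Step 5
Reactants: 7 4-{[4-(hydroxymethyl)-2-iodo-6-methoxyphenoxy]methyl}-2-methoxyphenyl acetate; 3 ethyl 5-iodoferulate
Product: 8 bis-iodide, ethyl (E)-3-[4-({4-[(4-acetoxy-3-methoxyphenyl)methoxy]-3-iodo-5-methoxyphenyl}methoxy)-3-iodo-5-methoxyphenyl]prop-2-enoate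
Conditions: PPh3 (1.3 equiv), DIAD (1.3 equiv), THF (concentrated), 0 °C to rt
Reagents that add atoms: none
Why: Second Mitsunobu etherification, pairing a primary alkoxy-stabilised benzylic alcohol with an acidic phenol whose ortho and para positions are blocked, so only O-alkylation is possible.

Step 6
Reactants: 8 bis-iodide; 9 ethyl diazoacetate
Product: 10 bis(diazoester), ethyl (E)-3-[4-({4-[(4-acetoxy-3-methoxyphenyl)methoxy]-3-(1-diazo-2-ethoxy-2-oxoethyl)-5-methoxyphenyl}methoxy)-3-(1-diazo-2-ethoxy-2-oxoethyl)-5-methoxyphenyl]prop-2-enoate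
Conditions: 9 (4 equiv), Pd(PPh3)4 (10 mol%), Ag2CO3 (1.0 equiv), Et3N (2.6 equiv), toluene, rt, dark
Reagents that add atoms: ethyl diazoacetate (9), CCOC(=O)C=[N+]=[N-]
Why: Palladium-catalysed cross-coupling of an aryl iodide with a diazoacetate (oxidative addition to zerovalent palladium, base-assisted palladation of the diazo carbon, reductive elimination with the diazo group retained at room temperature) should run at both iodides, the trans-disubstituted acrylate being too slow a Heck partner at this temperature.

Step 7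
Reactants: 10 bis(diazoester)
Product: 13 cis,cis-bis(dihydrobenzofuran) triester acetate (2S,3R at both rings), via outer-ring-closed monodiazoester 11 (not isolated), via inner-ring-closed monodiazoester 12 (not isolated)
Conditions: Rh2(R-PTTL)4 [dirhodium tetrakis(N-phthaloyl-(R)-tert-leucinate)] (4 mol%), toluene, −60 °C, slow addition of 10 at high dilution, 4 Å molecular sieves
Reagents that add atoms: none
Why: Each diazoester loses N2 at the dirhodium centre to give a donor/acceptor carbenoid whose carbon (future C3) inserts, through a hydride-transfer-like three-centre transition state, into the neighbouring benzylic C–H bond alpha to the ether oxygen (future C2), forming the C2–C3 bond. The closest known reaction type is the enantioselective intramolecular 1,5 C–H insertion of 2-(benzyloxy)aryl diazoacetates to cis-2-aryl-2,3-dihydrobenzofuran-3-carboxylates under chiral dirhodium carboxylate catalysis, here run twice in one molecule. Both five-membered oxygen rings (O1, C2, C3, C3a, C7a in the outer unit and the same atoms in the inner unit) close in this 1,5-insertion mode. C2 and C2' should be set by the chiral pocket of the catalyst in the assumed sense, while C3 and C3' follow as cis from the compact insertion transition state and are corrected in step 8; because one catalyst sets both sites, most wrong-sense events should end up in a separable diastereomer, not in the enantiomer. The step needs insertion to win over carbene dimerisation, alkene cyclopropanation and attack on other C–H bonds, which the 1,5 placement of a doubly activated (benzylic, alpha-oxygen) C–H bond, the electron-poor trans-disubstituted acrylate, the low temperature and the dilution should secure.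

Step 8
Reactants: 13 cis,cis-bis(dihydrobenzofuran) triester acetate
Product: 17 trans,trans phenol triester (2S,3S at both rings), via cis-cis phenol triester 14 (not isolated), via outer-trans inner-cis phenol triester 15 (not isolated), via outer-cis inner-trans phenol triester 16 (not isolated)
Conditions: NaOEt (2.5 equiv), EtOH/THF, 0 °C to rt; AcOH quench
Reagents that add atoms: none
Why: Ethoxide first cleaves the aryl acetate by transesterification and then equilibrates C3 and C3' through the ester enolates to the thermodynamically preferred 2,3-trans arrangement (base-mediated epimerisation), C2 and C2' staying intact because beta-elimination of the ring oxygen is a stereoelectronically poor reverse 5-endo process and the enolate is reprotonated quickly in ethanol.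

Step 9
Reactants: 17 trans,trans phenol triester
Product: 18 target, (E)-3-{(2S,3R)-2-[(2S,3R)-2-(4-hydroxy-3-methoxyphenyl)-3-(hydroxymethyl)-7-methoxy-2,3-dihydrobenzofuran-5-yl]-3-(hydroxymethyl)-7-methoxy-2,3-dihydrobenzofuran-5-yl}prop-2-en-1-ol
Conditions: i-Bu2AlH (DIBAL-H, 10 equiv), THF/toluene, −78 to 0 °C; aq. potassium sodium tartrate
Reagents that add atoms: none
Why: Excess DIBAL-H should reduce the two saturated esters to primary alcohols and the cinnamate by clean 1,2-reduction to the (E)-allylic alcohol (ester-to-alcohol hydride reduction) without touching the stereocentres, the phenol merely consuming one hydride.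

**Compound list**

1 | 5-iodovanillin (4-hydroxy-3-iodo-5-methoxybenzaldehyde) | COc1cc(C=O)cc(I)c1O | starting material
2 | ethyl (triphenylphosphoranylidene)acetate | CCOC(=O)C=P(c1ccccc1)(c1ccccc1)c1ccccc1 | starting material
3 | ethyl (E)-3-(4-hydroxy-3-iodo-5-methoxyphenyl)prop-2-enoate | CCOC(=O)/C=C/c1cc(I)c(O)c(OC)c1 | intermediate
4 | vanillin acetate (4-formyl-2-methoxyphenyl acetate) | COc1cc(C=O)ccc1OC(C)=O | starting material
5 | 4-(hydroxymethyl)-2-methoxyphenyl acetate | COc1cc(CO)ccc1OC(C)=O | intermediate
6 | 4-[(4-formyl-2-iodo-6-methoxyphenoxy)methyl]-2-methoxyphenyl acetate | COc1cc(C=O)cc(I)c1OCc1ccc(OC(C)=O)c(OC)c1 | intermediate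
7 | 4-{[4-(hydroxymethyl)-2-iodo-6-methoxyphenoxy]methyl}-2-methoxyphenyl acetate | COc1cc(CO)cc(I)c1OCc1ccc(OC(C)=O)c(OC)c1 | intermediate
8 | bis-iodide, ethyl (E)-3-[4-({4-[(4-acetoxy-3-methoxyphenyl)methoxy]-3-iodo-5-methoxyphenyl}methoxy)-3-iodo-5-methoxyphenyl]prop-2-enoate | CCOC(=O)/C=C/c1cc(I)c(OCc2cc(I)c(OCc3ccc(OC(C)=O)c(OC)c3)c(OC)c2)c(OC)c1 | intermediate
9 | ethyl diazoacetate | CCOC(=O)C=[N+]=[N-] | starting material
10 | bis(diazoester), both iodides of 8 replaced by C(=N2)CO2Et | CCOC(=O)/C=C/c1cc(C(=[N+]=[N-])C(=O)OCC)c(OCc2cc(C(=[N+]=[N-])C(=O)OCC)c(OCc3ccc(OC(C)=O)c(OC)c3)c(OC)c2)c(OC)c1 | intermediate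
11 | outer-ring-closed monodiazoester (not isolated): outer ring cis (2S,3R), inner diazoester still open | COc1cc([C@H]2Oc3c(OC)cc(COc4c(OC)cc(/C=C/C(=O)OCC)cc4C(=[N+]=[N-])C(=O)OCC)cc3[C@H]2C(=O)OCC)ccc1OC(C)=O | intermediate
12 | inner-ring-closed monodiazoester (not isolated): inner ring cis (2S,3R), outer diazoester still open | COc1cc(COc2c(OC)cc([C@H]3Oc4c(OC)cc(/C=C/C(=O)OCC)cc4[C@H]3C(=O)OCC)cc2C(=[N+]=[N-])C(=O)OCC)ccc1OC(C)=O | intermediate
13 | cis,cis-triester acetate, ethyl (2S,3R)-2-(4-acetoxy-3-methoxyphenyl)-5-{(2S,3R)-3-(ethoxycarbonyl)-5-[(E)-3-ethoxy-3-oxoprop-1-enyl]-7-methoxy-2,3-dihydrobenzofuran-2-yl}-7-methoxy-2,3-dihydrobenzofuran-3-carboxylate | COc1cc([C@H]2Oc3c(OC)cc([C@H]4Oc5c(OC)cc(/C=C/C(=O)OCC)cc5[C@H]4C(=O)OCC)cc3[C@H]2C(=O)OCC)ccc1OC(C)=O | intermediate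
14 | cis-cis phenol triester (not isolated): 13 without the acetyl group | COc1cc([C@H]2Oc3c(OC)cc([C@H]4Oc5c(OC)cc(/C=C/C(=O)OCC)cc5[C@H]4C(=O)OCC)cc3[C@H]2C(=O)OCC)ccc1O | intermediate
15 | outer-trans inner-cis phenol triester (not isolated): outer ring (2S,3S), inner ring (2S,3R) | COc1cc([C@H]2Oc3c(OC)cc([C@H]4Oc5c(OC)cc(/C=C/C(=O)OCC)cc5[C@H]4C(=O)OCC)cc3[C@@H]2C(=O)OCC)ccc1O | intermediate
16 | outer-cis inner-trans phenol triester (not isolated): outer ring (2S,3R), inner ring (2S,3S) | COc1cc([C@H]2Oc3c(OC)cc([C@H]4Oc5c(OC)cc(/C=C/C(=O)OCC)cc5[C@@H]4C(=O)OCC)cc3[C@H]2C(=O)OCC)ccc1O | intermediate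
17 | trans,trans phenol triester, ethyl (2S,3S)-5-{(2S,3S)-3-(ethoxycarbonyl)-5-[(E)-3-ethoxy-3-oxoprop-1-enyl]-7-methoxy-2,3-dihydrobenzofuran-2-yl}-2-(4-hydroxy-3-methoxyphenyl)-7-methoxy-2,3-dihydrobenzofuran-3-carboxylate | COc1cc([C@H]2Oc3c(OC)cc([C@H]4Oc5c(OC)cc(/C=C/C(=O)OCC)cc5[C@@H]4C(=O)OCC)cc3[C@@H]2C(=O)OCC)ccc1O | intermediate
18 | target, (E)-3-{(2S,3R)-2-[(2S,3R)-2-(4-hydroxy-3-methoxyphenyl)-3-(hydroxymethyl)-7-methoxy-2,3-dihydrobenzofuran-5-yl]-3-(hydroxymethyl)-7-methoxy-2,3-dihydrobenzofuran-5-yl}prop-2-en-1-ol | COc1cc([C@H]2Oc3c(OC)cc([C@H]4Oc5c(OC)cc(/C=C/CO)cc5[C@@H]4CO)cc3[C@@H]2CO)ccc1O | target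

**Step count and risks**

Total step count: 9. Longest linear sequence: 8 steps (4 → 5 → 6 → 7 → 8 → 10 → 13 → 17 → 18).

Steps most likely to fail:

Step 7. With two carbene precursors in one molecule, carbene–diazo coupling (azine or alkene formation) may compete, and uneven facial control at the two differently substituted benzylic sites may lower the share of the single diastereomer. The fallback closes one ring per operation; it sets out from 6 and comes back at 11. Aldehyde 6 would be coupled with 9 under the conditions of step 6 to give 4-{[2-(1-diazo-2-ethoxy-2-oxoethyl)-4-formyl-6-methoxyphenoxy]methyl}-2-methoxyphenyl acetate F1. Insertion with Rh2(R-PTTL)4 in toluene at −60 °C would close the outer ring alone to ethyl (2S,3R)-2-(4-acetoxy-3-methoxyphenyl)-5-formyl-7-methoxy-2,3-dihydrobenzofuran-3-carboxylate F2, which can be purified and enantio-enriched by crystallisation. NaBH4 at 0 °C would give ethyl (2S,3R)-2-(4-acetoxy-3-methoxyphenyl)-5-(hydroxymethyl)-7-methoxy-2,3-dihydrobenzofuran-3-carboxylate F3. Mitsunobu etherification with 3 would give the aryl iodide ether F4, and a single palladium-catalysed coupling with 9 would give 11, now isolated. A single insertion under the conditions of step 7 then leads to 13. Any partial epimerisation at C3 on the way is harmless because step 8 equilibrates this centre.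

Step 6. Oxidative addition and coupling at two iodides that each sit next to a twisted benzyloxy group may be slow, and palladium-carbene decomposition of diazo groups already installed may then take over. The fallback separates C–C bond formation from diazo formation; it sets out from 8 and comes back at 10. Negishi-type arylation of commercial ethyl (bromozincio)acetate (Reformatsky reagent; Pd(dba)2, P(t-Bu)3, THF, rt) at both iodides would give the bis(arylacetate) diethyl 2,2'-substituted triester F5. Regitz diazo transfer with 4-acetamidobenzenesulfonyl azide and DBU in MeCN, which acts only on the two aryl-activated methylene groups, would return to 10.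

Step 8. Beta-elimination of the ring oxygen from the C3 ester enolates (ring opening to stilbene esters) and reclosure may accompany epimerisation and scramble C2, and the phenoxide or conjugate addition of ethoxide to the acrylate may add further losses. The fallback avoids any base treatment of the ring esters by making the trans rings directly under auxiliary control; it sets out from 8 and comes back at 18. Ethyl (S)-lactate and pyrrolidine would give (S)-2-hydroxy-1-(pyrrolidin-1-yl)propan-1-one F6. Bromoacetyl bromide and pyridine would give its bromoacetate F7, and N,N'-ditosylhydrazine with DBU would convert this into the chiral diazoacetate F8. Coupling of 8 with F8 under the conditions of step 6 would give the bis(diazoester) with two lactamide esters F9. The matched enantiomer of Rh2(DOSP)4 [dirhodium tetrakis(N-(4-dodecylphenylsulfonyl)prolinate)] in CH2Cl2, the auxiliary and catalyst pairing known to favour 2,3-trans products of the (2S,3S) ester series, would give the trans,trans tris-ester acetate F10. DIBAL-H under the conditions of step 9 would reduce the auxiliary esters, the acrylate and the acetate to give 18.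

**Further compounds**

F1 | step 7 | 4-{[2-(1-diazo-2-ethoxy-2-oxoethyl)-4-formyl-6-methoxyphenoxy]methyl}-2-methoxyphenyl acetate | CCOC(=O)C(=[N+]=[N-])c1cc(C=O)cc(OC)c1OCc1ccc(OC(C)=O)c(OC)c1
F2 | step 7 | ethyl (2S,3R)-2-(4-acetoxy-3-methoxyphenyl)-5-formyl-7-methoxy-2,3-dihydrobenzofuran-3-carboxylate | COc1cc([C@H]2Oc3c(OC)cc(C=O)cc3[C@H]2C(=O)OCC)ccc1OC(C)=O
F3 | step 7 | ethyl (2S,3R)-2-(4-acetoxy-3-methoxyphenyl)-5-(hydroxymethyl)-7-methoxy-2,3-dihydrobenzofuran-3-carboxylate | COc1cc([C@H]2Oc3c(OC)cc(CO)cc3[C@H]2C(=O)OCC)ccc1OC(C)=O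
F4 | step 7 | ethyl (2S,3R)-2-(4-acetoxy-3-methoxyphenyl)-5-({4-[(E)-3-ethoxy-3-oxoprop-1-enyl]-2-iodo-6-methoxyphenoxy}methyl)-7-methoxy-2,3-dihydrobenzofuran-3-carboxylate | COc1cc([C@H]2Oc3c(OC)cc(COc4c(OC)cc(/C=C/C(=O)OCC)cc4I)cc3[C@H]2C(=O)OCC)ccc1OC(C)=O
F5 | step 6 | bis(arylacetate), both iodides of 8 replaced by CH2CO2Et | CCOC(=O)/C=C/c1cc(CC(=O)OCC)c(OCc2cc(CC(=O)OCC)c(OCc3ccc(OC(C)=O)c(OC)c3)c(OC)c2)c(OC)c1
F6 | step 8 | (S)-2-hydroxy-1-(pyrrolidin-1-yl)propan-1-one | C[C@H](O)C(=O)N1CCCC1
F7 | step 8 | (S)-1-oxo-1-(pyrrolidin-1-yl)propan-2-yl 2-bromoacetate | C[C@H](OC(=O)CBr)C(=O)N1CCCC1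
F8 | step 8 | (S)-1-oxo-1-(pyrrolidin-1-yl)propan-2-yl 2-diazoacetate | C[C@H](OC(=O)C=[N+]=[N-])C(=O)N1CCCC1
F9 | step 8 | bis(diazoester) as 10 but with two (S)-1-oxo-1-(pyrrolidin-1-yl)propan-2-yl diazoesters | CCOC(=O)/C=C/c1cc(C(=[N+]=[N-])C(=O)O[C@@H](C)C(=O)N2CCCC2)c(OCc2cc(C(=[N+]=[N-])C(=O)O[C@@H](C)C(=O)N3CCCC3)c(OCc3ccc(OC(C)=O)c(OC)c3)c(OC)c2)c(OC)c1
F10 | step 8 | trans,trans tris-ester acetate, (2S,3S) at both rings, both C3 esters (S)-1-oxo-1-(pyrrolidin-1-yl)propan-2-yl | COc1cc([C@H]2Oc3c(OC)cc([C@H]4Oc5c(OC)cc(/C=C/C(=O)OCC)cc5[C@@H]4C(=O)O[C@@H](C)C(=O)N4CCCC4)cc3[C@@H]2C(=O)O[C@@H](C)C(=O)N2CCCC2)ccc1OC(C)=O
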